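**Plan**

Numbering: oxane O1, C2 (aryl), C3, C4 (OH), C5, C6 (arylethyl); the C3 side chain is a hept-1-enyl unit C1'–C7' (C3' branch point, C5' carbinol).
Retrosynthesis: C4 and C6 are taken to the ketone and enol-ether levels, O1–C6 is cut (ring closure of a β-hydroxy ynone), then C2–C3 and C4–C5 are cut together to leave an aryl aldehyde, a terminal alkyne and a δ-lactone; the lactone is cut at C3–C3' (allylic alkylation) and C3'–C4' (aldol).
Enabling feature: C4 lies δ to the C5' oxygen (C4–C3–C3'–C4'–C5'–O), so C3–C4 can sit in a temporary six-membered lactone ring O–C5'–C4'–C3'–C3–C4, where C3 is an enolate carbon and C4 an acyl carbon.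
Forward order: raspberry ketone (used twice), 4-silyloxybenzaldehyde (used twice), a two-carbon ylide and Meldrum's acid give the cis-lactone; a three-component union builds the C2–C8 chain on it and opens the lactone; the oxane closes at O1–C6; two hydride additions and desilylation finish.
Stereochemistry: C3' from a catalyst-controlled Mukaiyama aldol (set as a carbinol, then replaced with retention by double inversion on palladium); C5' by 1,3-syn reduction; C3 and C2 from the lactone ring (attack anti to the styryl group, chair anti-aldol); C6 by axial and C4 by equatorial hydride delivery.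

Key step: step 9

Remark: Ar stands for 4-(tert-butyldimethylsilyloxy)phenyl in all names; it is assumed that these aryl silyl ethers tolerate the amide, acetylide and borohydride reagents at −78 °C, as phenol silyl ethers normally do.

**Route**

Step 1
Reactants: 1 4-(4-hydroxyphenyl)butan-2-one (raspberry ketone)
Product: 2 4-Ar-butan-2-one
Conditions: TBSCl, imidazole, DMF, 0 °C → rt
Reagents that add atoms: tert-butyldimethylsilyl chloride, CC(C)(C)[Si](C)(C)Cl
Why: Imidazole-promoted silylation masks the acidic phenol before the enolate chemistry that follows; no stereocenter is involved.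

Step 2
Reactants: 2 4-Ar-butan-2-one
Product: 4 tert-butyldimethyl{4-[3-(trimethylsilyloxy)but-3-en-1-yl]phenoxy}silane, via kinetic lithium enolate 3 (not isolated)
Conditions: LiN(iPr)2 (1.1 equiv), THF, −78 °C; Me3SiCl, −78 → 0 °C
Reagents that add atoms: chlorotrimethylsilane, C[Si](C)(C)Cl
Why: The hindered amide base removes a methyl proton of the methyl ketone under kinetic control, and O-silylation of that enolate should give the terminal silyl enol ether (kinetic enolate trapping).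

Step 3
Reactants: 5 4-(tert-butyldimethylsilyloxy)benzaldehyde; 6 (triphenylphosphoranylidene)acetaldehyde
Product: 7 (E)-3-Ar-prop-2-enal
Conditions: toluene, 80 °C
Reagents that add atoms: none
Why: Wittig olefination with the stabilised formylmethylene ylide is E-selective and should stop after one homologation because the conjugated enal is the less electrophilic aldehyde.

Step 4
Reactants: 4 tert-butyldimethyl{4-[3-(trimethylsilyloxy)but-3-en-1-yl]phenoxy}silane; 7 (E)-3-Ar-prop-2-enal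
Product: 8 (5S,6E)-5-hydroxy-1,7-di-Ar-hept-6-en-3-one
Conditions: SiCl4 (1.1 equiv), (S,S)-configured binaphthyl-2,2'-diamine-derived bisphosphoramide (5 mol %, the antipode that opens the Si face of 7), iPr2NEt (cat.), CH2Cl2, −78 °C; aq. NaHCO3
Reagents that add atoms: none
Why: In this Lewis-base-activated Mukaiyama aldol addition the chiral phosphoramide-bound trichlorosilyl cation activates the conjugated aldehyde, and 1,2-addition of the enol ether to its Si face should set the (S)-carbinol, the future C3', under catalyst control.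

Step 5
Reactants: 8 (5S,6E)-5-hydroxy-1,7-di-Ar-hept-6-en-3-one
Product: 10 (3S,5S,6E)-1,7-di-Ar-hept-6-ene-3,5-diol, via O-diethylboryl chelate 9 (not isolated)
Conditions: Et2BOMe, THF/MeOH (4:1), −78 °C; NaBH4; AcOH; MeOH azeotrope
Reagents that add atoms: none
Why: In the Narasaka–Prasad reduction the boron chelate holds the hydroxy ketone in a half-chair that external hydride attacks axially, which should give the 1,3-syn diol and so set the future C5' from the existing carbinol.

Step 6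
Reactants: 10 (3S,5S,6E)-1,7-di-Ar-hept-6-ene-3,5-diol
Product: 11 (4S,6S)-4-[(E)-2-Ar-ethenyl]-6-(2-Ar-ethyl)-1,3-dioxan-2-one
Conditions: CDI, DMAP (cat.), CH2Cl2, rt → 40 °C
Reagents that add atoms: 1,1'-carbonyldiimidazole, O=C(n1ccnc1)n1ccnc1
Why: Carbonylation of the syn-1,3-diol should give the six-membered cyclic carbonate with both substituents equatorial, which turns the allylic oxygen into a leaving group and masks the other hydroxyl at once.

Step 7
Reactants: 11 (4S,6S)-4-[(E)-2-Ar-ethenyl]-6-(2-Ar-ethyl)-1,3-dioxan-2-one; 12 Meldrum's acid (2,2-dimethyl-1,3-dioxane-4,6-dione)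
Product: 14 (4R,6S)-4-[(E)-2-Ar-ethenyl]-6-(2-Ar-ethyl)oxan-2-one, via C-allylated Meldrum's acid 13 (not isolated)
Conditions: Pd2(dba)3 (2.5 mol %; dba = dibenzylideneacetone), PPh3 (10 mol %), 12 (3 equiv), THF, rt; then toluene, 100 °C
Reagents that add atoms: none
Why: In this Tsuji–Trost alkylation zerovalent palladium ionises the allylic C–O bond with inversion and loss of CO2, the freed alkoxide deprotonates 12, and its anion should attack the allyl terminus remote from the aryl group anti to palladium (net retention, styrene conjugation kept), after which heating lets the C5' hydroxyl open the Meldrum ring and the malonic half-acid lose CO2 to give the cis-lactone.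

Step 8
Reactants: 2 4-Ar-butan-2-one
Product: 17 tert-butyl[4-(but-3-yn-1-yl)phenoxy]dimethylsilane, via kinetic potassium enolate 15 (not isolated), via enol diethyl phosphate 16 (not isolated)
Conditions: KN(SiMe3)2 (1.05 equiv), THF, −78 °C; ClP(O)(OEt)2, −78 °C → rt; LiN(iPr)2 (3.4 equiv), −78 °C → rt; aq. NH4Cl
Reagents that add atoms: none
Why: KN(SiMe3)2 removes a methyl proton of the methyl ketone under kinetic control, the potassium enolate is O-phosphorylated, and LiN(iPr)2 (one equivalent is taken up by the HN(SiMe3)2 set free) then eliminates diethyl phosphate from the terminal enol phosphate to give the terminal alkyne regioselectively (methyl ketone to alkyne conversion through an enol phosphate).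

Step 9
Reactants: 14 (4R,6S)-4-[(E)-2-Ar-ethenyl]-6-(2-Ar-ethyl)oxan-2-one; 5 4-(tert-butyldimethylsilyloxy)benzaldehyde; 17 tert-butyl[4-(but-3-yn-1-yl)phenoxy]dimethylsilane
Product: 21 (6R,7S,9S)-9-hydroxy-6-[(S)-hydroxy(Ar)methyl]-1,11-di-Ar-7-[(E)-2-Ar-ethenyl]undec-3-yn-5-one, via lactone lithium enolate 18 (not isolated), via lithium aldolate 19 (not isolated), via lithium acetylide 20 (not isolated)
Conditions: LiN(iPr)2 (1.1 equiv), THF, −78 °C; 5 (1.0 equiv), −78 °C; 20 (from 17 (3 equiv), n-BuLi, THF, −78 °C), −78 → −50 °C; AcOH, −78 °C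
Reagents that add atoms: none
Why: LiN(iPr)2 turns 14 into the ring-locked enolate 18, which adds to 5 through a closed six-membered chair transition state to give aldolate 19 (C2–C3 bond), and acetylide 20 then attacks the lithium-chelated lactone carbonyl C4 of 19 (C4–C5 bond) to give a lactol alkoxide that opens to ynone 21 on protonation and frees the C5' hydroxyl. The closest known reaction types are the aldol addition of δ-lactone enolates and the mono-addition of lithium acetylides to lactones, run here back to back in the manner of an enolate-trapping three-component coupling. No ring is closed in this step: the temporary lactone O–C5'–C4'–C3'–C3–C4 is opened, and the oxane closes in step 10. C3 is set by approach of 5 to the enolate face anti to the neighbouring equatorial styryl group at C3' (3,4-trans on the lactone), and C2 by the chair transition state of an enolate whose carbon substituent is held trans to O–Li by the ring, which places the aryl group equatorial and should give the anti (2S) aldolate. The step needs anti over syn simple diastereoselection, addition of only one acetylide and no retro-aldol cleavage: the fixed enolate geometry and the all-equatorial lactone serve the first, the persistence of the lactol alkoxide at −78 °C the second, and the low temperature with an acidic quench before warming the third.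

Step 10
Reactants: 21 (6R,7S,9S)-9-hydroxy-6-[(S)-hydroxy(Ar)methyl]-1,11-di-Ar-7-[(E)-2-Ar-ethenyl]undec-3-yn-5-one
Product: 22 (2S,3R)-2-Ar-6-(2-Ar-ethyl)-3-[(1E,3S,5S)-5-hydroxy-1,7-di-Ar-hept-1-en-3-yl]-2,3-dihydro-4H-pyran-4-one
Conditions: AgOSO2CF3 (10 mol %), CH2Cl2, rt
Reagents that add atoms: none
Why: Silver-promoted 6-endo-dig oxa-Michael addition of the C2 hydroxyl to the ynone should close the oxane as a vinylogous ester, since the C5' hydroxyl could reach C6 only through an eight-membered ring, and the epimerisable C3 rests trans to the C2 aryl group.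

Step 11
Reactants: 22 (2S,3R)-2-Ar-6-(2-Ar-ethyl)-3-[(1E,3S,5S)-5-hydroxy-1,7-di-Ar-hept-1-en-3-yl]-2,3-dihydro-4H-pyran-4-one
Product: 23 (2S,3R,6S)-2-Ar-6-(2-Ar-ethyl)-3-[(1E,3S,5S)-5-hydroxy-1,7-di-Ar-hept-1-en-3-yl]oxan-4-one
Conditions: LiBH(s-Bu)3 (2.2 equiv), THF, −78 °C; aq. NH4Cl
Reagents that add atoms: none
Why: In this conjugate reduction the bulky trialkylborohydride should add hydride to C6 along the axial trajectory of the half-chair, so the arylethyl group ends equatorial and cis to the C2 aryl group, and the enolate is protonated on work-up.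

Step 12
Reactants: 23 (2S,3R,6S)-2-Ar-6-(2-Ar-ethyl)-3-[(1E,3S,5S)-5-hydroxy-1,7-di-Ar-hept-1-en-3-yl]oxan-4-one
Product: 24 (2S,3S,4S,6S)-2-Ar-6-(2-Ar-ethyl)-3-[(1E,3S,5S)-5-hydroxy-1,7-di-Ar-hept-1-en-3-yl]oxan-4-ol
Conditions: LiBH(s-Bu)3 (3 equiv), THF, −78 °C; aq. NH4Cl
Reagents that add atoms: none
Why: The bulky hydride should attack the chair ketone, whose three substituents are equatorial, from the equatorial side and give the axial C4 alcohol (trialkylborohydride reduction of a cyclic ketone).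

Step 13
Reactants: 24 (2S,3S,4S,6S)-2-Ar-6-(2-Ar-ethyl)-3-[(1E,3S,5S)-5-hydroxy-1,7-di-Ar-hept-1-en-3-yl]oxan-4-ol
Product: 25 blepharocalyxin C
Conditions: Bu4NF, AcOH (5 equiv each), THF, 0 °C → rt
Reagents that add atoms: none
Why: Fluoride should cleave the four aryl silyl ethers, with acetic acid buffering the phenoxides so that the 4-hydroxybenzylic ether at C2 is not opened through a quinone methide.

**Compound list**

1 | 4-(4-hydroxyphenyl)butan-2-one (raspberry ketone) | CC(=O)CCc1ccc(O)cc1 | starting material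
2 | 4-Ar-butan-2-one | CC(=O)CCc1ccc(O[Si](C)(C)C(C)(C)C)cc1 | intermediate
3 | kinetic lithium enolate of 2 (lithium 4-Ar-but-1-en-2-olate) | [Li]OC(=C)CCc1ccc(O[Si](C)(C)C(C)(C)C)cc1 | intermediate
4 | tert-butyldimethyl{4-[3-(trimethylsilyloxy)but-3-en-1-yl]phenoxy}silane | C=C(CCc1ccc(O[Si](C)(C)C(C)(C)C)cc1)O[Si](C)(C)C | intermediate
5 | 4-(tert-butyldimethylsilyloxy)benzaldehyde | O=Cc1ccc(O[Si](C)(C)C(C)(C)C)cc1 | starting material
6 | (triphenylphosphoranylidene)acetaldehyde | O=CC=P(c1ccccc1)(c1ccccc1)c1ccccc1 | starting material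
7 | (E)-3-Ar-prop-2-enal | O=C/C=C/c1ccc(O[Si](C)(C)C(C)(C)C)cc1 | intermediate
8 | (5S,6E)-5-hydroxy-1,7-di-Ar-hept-6-en-3-one | CC(C)(C)[Si](C)(C)Oc1ccc(/C=C/[C@H](CC(=O)CCc2ccc(O[Si](C)(C)C(C)(C)C)cc2)O)cc1 | intermediate
9 | O-diethylboryl chelate of 8 | CC(C)(C)[Si](C)(C)Oc1ccc(/C=C/[C@H](CC(=O)CCc2ccc(O[Si](C)(C)C(C)(C)C)cc2)OB(CC)CC)cc1 | intermediate
10 | (3S,5S,6E)-1,7-di-Ar-hept-6-ene-3,5-diol (syn) | CC(C)(C)[Si](C)(C)Oc1ccc(/C=C/[C@H](C[C@@H](O)CCc2ccc(O[Si](C)(C)C(C)(C)C)cc2)O)cc1 | intermediate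
11 | (4S,6S)-4-[(E)-2-Ar-ethenyl]-6-(2-Ar-ethyl)-1,3-dioxan-2-one (cis) | CC(C)(C)[Si](C)(C)Oc1ccc(/C=C/[C@@H]2C[C@H](CCc3ccc(O[Si](C)(C)C(C)(C)C)cc3)OC(=O)O2)cc1 | intermediate
12 | Meldrum's acid (2,2-dimethyl-1,3-dioxane-4,6-dione) | CC1(C)OC(=O)CC(=O)O1 | starting material
13 | 5-[(1E,3S,5S)-5-hydroxy-1,7-di-Ar-hept-1-en-3-yl]-2,2-dimethyl-1,3-dioxane-4,6-dione | CC(C)(C)[Si](C)(C)Oc1ccc(/C=C/[C@H](C[C@@H](O)CCc2ccc(O[Si](C)(C)C(C)(C)C)cc2)C2C(=O)OC(C)(C)OC2=O)cc1 | intermediate
14 | (4R,6S)-4-[(E)-2-Ar-ethenyl]-6-(2-Ar-ethyl)oxan-2-one (cis) | CC(C)(C)[Si](C)(C)Oc1ccc(/C=C/[C@@H]2C[C@H](CCc3ccc(O[Si](C)(C)C(C)(C)C)cc3)OC(=O)C2)cc1 | intermediate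
15 | kinetic potassium enolate of 2 (potassium 4-Ar-but-1-en-2-olate) | [K]OC(=C)CCc1ccc(O[Si](C)(C)C(C)(C)C)cc1 | intermediate
16 | diethyl 4-Ar-but-1-en-2-yl phosphate | C=C(CCc1ccc(O[Si](C)(C)C(C)(C)C)cc1)OP(=O)(OCC)OCC | intermediate
17 | tert-butyl[4-(but-3-yn-1-yl)phenoxy]dimethylsilane | C#CCCc1ccc(O[Si](C)(C)C(C)(C)C)cc1 | intermediate
18 | lithium enolate of lactone 14 (C3=C(OLi) of the oxan-2-one) | CC(C)(C)[Si](C)(C)Oc1ccc(/C=C/[C@@H]2C[C@H](CCc3ccc(O[Si](C)(C)C(C)(C)C)cc3)OC(O[Li])=C2)cc1 | intermediate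
19 | lithium (S)-Ar[(3R,4S,6S)-2-oxo-6-(2-Ar-ethyl)-4-((E)-2-Ar-ethenyl)oxan-3-yl]methanolate | CC(C)(C)[Si](C)(C)Oc1ccc(/C=C/[C@@H]2C[C@H](CCc3ccc(O[Si](C)(C)C(C)(C)C)cc3)OC(=O)[C@H]2[C@@H](c2ccc(O[Si](C)(C)C(C)(C)C)cc2)O[Li])cc1 | intermediate
20 | lithium acetylide of 17 (4-Ar-but-1-yn-1-yllithium) | [Li]C#CCCc1ccc(O[Si](C)(C)C(C)(C)C)cc1 | intermediate
21 | (6R,7S,9S)-9-hydroxy-6-[(S)-hydroxy(Ar)methyl]-1,11-di-Ar-7-[(E)-2-Ar-ethenyl]undec-3-yn-5-one | CC(C)(C)[Si](C)(C)Oc1ccc(/C=C/[C@H](C[C@@H](O)CCc2ccc(O[Si](C)(C)C(C)(C)C)cc2)[C@@H](C(=O)C#CCCc2ccc(O[Si](C)(C)C(C)(C)C)cc2)[C@@H](c2ccc(O[Si](C)(C)C(C)(C)C)cc2)O)cc1 | intermediate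
22 | (2S,3R)-2-Ar-6-(2-Ar-ethyl)-3-[(1E,3S,5S)-5-hydroxy-1,7-di-Ar-hept-1-en-3-yl]-2,3-dihydro-4H-pyran-4-one | CC(C)(C)[Si](C)(C)Oc1ccc(/C=C/[C@H](C[C@@H](O)CCc2ccc(O[Si](C)(C)C(C)(C)C)cc2)[C@@H]2[C@@H](c3ccc(O[Si](C)(C)C(C)(C)C)cc3)OC(CCc3ccc(O[Si](C)(C)C(C)(C)C)cc3)=CC2=O)cc1 | intermediate
23 | (2S,3R,6S)-2-Ar-6-(2-Ar-ethyl)-3-[(1E,3S,5S)-5-hydroxy-1,7-di-Ar-hept-1-en-3-yl]oxan-4-one | CC(C)(C)[Si](C)(C)Oc1ccc(/C=C/[C@H](C[C@@H](O)CCc2ccc(O[Si](C)(C)C(C)(C)C)cc2)[C@@H]2[C@@H](c3ccc(O[Si](C)(C)C(C)(C)C)cc3)O[C@@H](CCc3ccc(O[Si](C)(C)C(C)(C)C)cc3)CC2=O)cc1 | intermediate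
24 | (2S,3S,4S,6S)-2-Ar-6-(2-Ar-ethyl)-3-[(1E,3S,5S)-5-hydroxy-1,7-di-Ar-hept-1-en-3-yl]oxan-4-ol | CC(C)(C)[Si](C)(C)Oc1ccc(/C=C/[C@H](C[C@@H](O)CCc2ccc(O[Si](C)(C)C(C)(C)C)cc2)[C@@H]2[C@@H](c3ccc(O[Si](C)(C)C(C)(C)C)cc3)O[C@@H](CCc3ccc(O[Si](C)(C)C(C)(C)C)cc3)C[C@@H]2O)cc1 | intermediate
25 | blepharocalyxin C, (2S,3S,4S,6S)-2-(4-hydroxyphenyl)-6-[2-(4-hydroxyphenyl)ethyl]-3-[(1E,3S,5S)-5-hydroxy-1,7-bis(4-hydroxyphenyl)hept-1-en-3-yl]oxan-4-ol | Oc1ccc(/C=C/[C@H](C[C@@H](O)CCc2ccc(O)cc2)[C@@H]2[C@@H](c3ccc(O)cc3)O[C@@H](CCc3ccc(O)cc3)C[C@@H]2O)cc1 | target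

**Count and risks**

Total steps: 13. Longest linear sequence: 11 (steps 1, 2, 4, 5, 6, 7, 9, 10, 11, 12, 13).

Steps most likely to fail:

Step 9. The aldol addition may show poor simple diastereoselection at C2, and the aldolate may undergo retro-aldol cleavage or incomplete acyl substitution while it waits for the acetylide. The fallback sets out from 14 and comes back at 21; it separates the two bond formations and sets C2 by catalyst-controlled reduction instead of by the aldol. Enolate 18 is condensed with 5 without regard to the carbinol configuration to give the (3R,4S,6S)-3-[hydroxy(Ar)methyl]-6-(2-Ar-ethyl)-4-[(E)-2-Ar-ethenyl]oxan-2-ones F1 as a mixture of carbinol epimers. Dess–Martin oxidation converts them into the 3-aroyl lactone F2, whose C3 is stereolabile and settles trans to the styryl group. Asymmetric transfer hydrogenation with dynamic kinetic resolution (RuCl[(S,S)-TsDPEN](p-cymene), HCO2H/Et3N) should then give the single (S)-carbinol hydroxy lactone F3, the protonated form of 19. F3 is treated with an excess of 20 (one equivalent is consumed by the hydroxyl) at −78 °C and quenched with AcOH to give 21.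

Step 7. The nucleophile may attack the benzylic terminus of the aryl-substituted allyl–palladium intermediate, configuration may erode through allyl–palladium exchange, or the tethered alkoxide may O-alkylate. The fallback sets out from 10 and comes back at 14; it makes the C3–C3' bond intramolecularly so that ring size dictates the regiochemistry. Both hydroxyls of 10 are acylated with methyl malonyl chloride and pyridine to give the bis(methyl malonate) F4. With Pd(PPh3)4 and NaH the allylic malonate ionises and the malonate tethered through the C5' oxygen closes the six-membered ring at C3' (attack at the benzylic carbon would need an eight-membered ring), giving the 3-methoxycarbonyl lactone F5 with overall retention. Krapcho demethoxycarbonylation (LiCl, wet DMSO, heat) then gives 14.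

Step 11. The vinylogous ester may undergo 1,2-reduction, or the enolate may eliminate the ring oxygen, so the conjugate reduction may give mixtures. The fallback sets out from 17 and 14 and comes back at 23; it avoids the alkyne oxidation level, so no conjugate reduction is needed. Hydrozirconation of 17 with Cp2Zr(H)Cl and iodinolysis gives the (E)-vinyl iodide F6. Halogen–lithium exchange with t-BuLi at −78 °C gives the (E)-vinyllithium F7, which replaces 20 in the union with 19 (made from 14 and 5 as in step 9) to give the β'-hydroxy enone F8. Acid-catalysed (p-TsOH) intramolecular oxa-Michael addition of the C2 hydroxyl then closes the oxane directly to the thermodynamically preferred all-equatorial ketone 23.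

**Further compounds**

F1 | step 9 | (3R,4S,6S)-3-[hydroxy(Ar)methyl]-6-(2-Ar-ethyl)-4-[(E)-2-Ar-ethenyl]oxan-2-one, mixture of carbinol epimers | CC(C)(C)[Si](C)(C)Oc1ccc(/C=C/[C@@H]2C[C@H](CCc3ccc(O[Si](C)(C)C(C)(C)C)cc3)OC(=O)[C@H]2C(O)c2ccc(O[Si](C)(C)C(C)(C)C)cc2)cc1
F2 | step 9 | (4S,6S)-3-(Ar-carbonyl)-6-(2-Ar-ethyl)-4-[(E)-2-Ar-ethenyl]oxan-2-one (C3 stereolabile) | CC(C)(C)[Si](C)(C)Oc1ccc(/C=C/[C@@H]2C[C@H](CCc3ccc(O[Si](C)(C)C(C)(C)C)cc3)OC(=O)C2C(=O)c2ccc(O[Si](C)(C)C(C)(C)C)cc2)cc1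
F3 | step 9 | (3R,4S,6S)-3-[(S)-hydroxy(Ar)methyl]-6-(2-Ar-ethyl)-4-[(E)-2-Ar-ethenyl]oxan-2-one | CC(C)(C)[Si](C)(C)Oc1ccc(/C=C/[C@@H]2C[C@H](CCc3ccc(O[Si](C)(C)C(C)(C)C)cc3)OC(=O)[C@H]2[C@@H](c2ccc(O[Si](C)(C)C(C)(C)C)cc2)O)cc1
F4 | step 7 | (3S,5S,6E)-1,7-di-Ar-hept-6-ene-3,5-diyl bis(methyl malonate) | CC(C)(C)[Si](C)(C)Oc1ccc(/C=C/[C@H](C[C@@H](OC(=O)CC(=O)OC)CCc2ccc(O[Si](C)(C)C(C)(C)C)cc2)OC(=O)CC(=O)OC)cc1
F5 | step 7 | methyl (4S,6S)-2-oxo-6-(2-Ar-ethyl)-4-[(E)-2-Ar-ethenyl]oxane-3-carboxylate (C3 stereolabile) | CC(C)(C)[Si](C)(C)Oc1ccc(/C=C/[C@@H]2C[C@H](CCc3ccc(O[Si](C)(C)C(C)(C)C)cc3)OC(=O)C2C(=O)OC)cc1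
F6 | step 11 | tert-butyl{4-[(E)-4-iodobut-3-en-1-yl]phenoxy}dimethylsilane | I/C=C/CCc1ccc(O[Si](C)(C)C(C)(C)C)cc1
F7 | step 11 | (E)-4-Ar-but-1-en-1-yllithium | [Li]/C=C/CCc1ccc(O[Si](C)(C)C(C)(C)C)cc1
F8 | step 11 | (3E,6R,7S,9S)-9-hydroxy-6-[(S)-hydroxy(Ar)methyl]-1,11-di-Ar-7-[(E)-2-Ar-ethenyl]undec-3-en-5-one | CC(C)(C)[Si](C)(C)Oc1ccc(/C=C/[C@H](C[C@@H](O)CCc2ccc(O[Si](C)(C)C(C)(C)C)cc2)[C@@H](C(=O)/C=C/CCc2ccc(O[Si](C)(C)C(C)(C)C)cc2)[C@@H](c2ccc(O[Si](C)(C)C(C)(C)C)cc2)O)cc1
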